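**Plan**

1. Feature: numbering the ring C1 (quaternary oxirane carbon bearing C7H2OBz), C2 (CHOBz), C3 (CHOH), C4=C5 and C6 (oxirane CH), the four contiguous oxygen-bearing carbons C6–C1–C2–C3 beside the C4=C5 bond are carbons 2 to 5 of a hexopyranoside. The cyclohexene ring is therefore a pyranose carbon chain closed by one C–C bond.
2. Retrosynthesis: C3–OH goes back to a C3 ketone and C4=C5 to a C5 carbinol. The C4–C5 bond is then cut (aldol) to give a 6-deoxyhex-5-enopyranoside, whose enol ether comes from a 4,6-O-benzylidene acetal. C7 comes from a vinyl group added to a 3-ulose, and the oxirane from a tertiary alkoxide and a C-2 mesylate.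
3. Forward order of rings: pyranose ring of methyl α-D-mannopyranoside, then the dioxane acetal (step 1), the oxirane (step 6), opening of the acetal (step 9), and the carbocycle formed as the pyranose ring opens (step 11); enone and allylic alcohol follow.
4. Stereochemistry: target C2 is C-4 of D-mannose. C1 is set by equatorial vinyl addition to the 3-ulose, C6 by SN2 inversion of the axial manno C-2 mesylate, and C3 by Luche reduction anti to the C2 benzoate.

Key step: step 11

Assumption: the carbinol centre C5 of 19 is drawn with the hydroxyl trans to the oxirane oxygen; either epimer serves, because this centre becomes sp2 in step 12. Pyranosides carry sugar numbering (C-1 to C-6); carbocycles carry the ring numbering of line 1.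

**Step 1**
Reactants: 1 methyl α-D-mannopyranoside; 2 benzaldehyde dimethyl acetal
Product: 3 methyl 4,6-O-[(R)-benzylidene]-α-D-mannopyranoside
Conditions: PhCH(OMe)2 (1.1 equiv), HBF4·OEt2 (cat.), DMF, rt
Reagents that add atoms: benzaldehyde dimethyl acetal (2), COC(OC)c1ccccc1
Why: Acid-catalysed transacetalisation (benzylidene acetal formation) should settle on the trans-fused six-membered 4,6-acetal with equatorial phenyl, and the small excess of 2 should leave the cis-2,3-diol free.

**Step 2**
Reactants: 3 methyl 4,6-O-benzylidene-α-D-mannopyranoside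
Product: 5 methyl 4,6-O-benzylidene-3-O-(4-methoxybenzyl)-α-D-mannopyranoside, via 2,3-O-dibutylstannylene acetal 4 (not isolated)
Conditions: Bu2SnO, toluene, reflux (Dean–Stark); then PMBCl, Bu4NI (cat.), 90 °C
Reagents that add atoms: 4-methoxybenzyl chloride, COc1ccc(CCl)cc1; dibutyltin oxide, CCCC[Sn](=O)CCCC (its atoms remain only in 4)
Why: Stannylene-acetal-mediated alkylation of a cis-diol takes place at the equatorial oxygen, so O-3 should be etherified and the axial 2-OH left free.

**Step 3**
Reactants: 5 methyl 4,6-O-benzylidene-3-O-(4-methoxybenzyl)-α-D-mannopyranoside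
Product: 6 methyl 4,6-O-benzylidene-2-O-methanesulfonyl-3-O-(4-methoxybenzyl)-α-D-mannopyranoside
Conditions: MsCl, Et3N, CH2Cl2, 0 °C
Reagents that add atoms: methanesulfonyl chloride, CS(=O)(=O)Cl
Why: Sulfonylation of the only free hydroxyl puts the leaving group on the β-face at C-2 without touching its configuration.

**Step 4**
Reactants: 6 methyl 4,6-O-benzylidene-2-O-methanesulfonyl-3-O-(4-methoxybenzyl)-α-D-mannopyranoside
Product: 7 methyl 4,6-O-benzylidene-2-O-methanesulfonyl-α-D-mannopyranoside
Conditions: DDQ, CH2Cl2–pH 7 buffer, rt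
Reagents that add atoms: none
Why: Oxidative cleavage of the electron-rich 4-methoxybenzyl ether by DDQ should spare the benzylidene acetal and the mesylate.

**Step 5**
Reactants: 7 methyl 4,6-O-benzylidene-2-O-methanesulfonyl-α-D-mannopyranoside
Product: 8 methyl 4,6-O-benzylidene-2-O-methanesulfonyl-α-D-arabino-hexopyranosid-3-ulose
Conditions: Dess–Martin periodinane, CH2Cl2, rt
Reagents that add atoms: none
Why: Dess–Martin oxidation gives the 3-ulose under non-basic conditions, which should protect the axial α-mesyloxy centre C-2 from epimerisation and β-elimination.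

**Step 6**
Reactants: 8 methyl 4,6-O-benzylidene-2-O-methanesulfonyl-α-D-arabino-hexopyranosid-3-ulose; 9 vinylmagnesium bromide
Product: 11 methyl 2,3-anhydro-4,6-O-benzylidene-3-C-vinyl-α-D-allopyranoside, via hydroxy mesylate 10 (not isolated)
Conditions: CH2=CHMgBr, CeCl3, THF, −78 °C; then MeOH, K2CO3, rt
Reagents that add atoms: vinylmagnesium bromide (9), C=C[Mg]Br
Why: Carbonyl addition of the weakly basic vinylcerium reagent should come from the equatorial β-direction, away from the axial anomeric methoxy group that shields the α-face, so that O-3 becomes axial and antiperiplanar to the axial C-2 mesylate, and base then closes the oxirane by intramolecular Williamson SN2 displacement with inversion at C-2 (allo epoxide, branch carbon trans to the oxirane oxygen).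

**Step 7**
Reactants: 11 methyl 2,3-anhydro-4,6-O-benzylidene-3-C-vinyl-α-D-allopyranoside
Product: 13 methyl 2,3-anhydro-4,6-O-benzylidene-3-C-(hydroxymethyl)-α-D-allopyranoside, via epoxy aldehyde 12 (not isolated)
Conditions: O3, CH2Cl2–MeOH, −78 °C; then NaBH4, −78 → 0 °C
Reagents that add atoms: ozone, [O-][O+]=O
Why: Ozonolysis with reductive borohydride work-up should cleave the vinyl group much faster than ozone attacks the acetal C–H at −78 °C and reduce the epoxy aldehyde to the primary alcohol without disturbing the oxirane or C-3.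

**Step 8**
Reactants: 13 methyl 2,3-anhydro-4,6-O-benzylidene-3-C-(hydroxymethyl)-α-D-allopyranoside; 14 benzoyl chloride
Product: 15 methyl 2,3-anhydro-3-C-(benzoyloxymethyl)-4,6-O-benzylidene-α-D-allopyranoside
Conditions: BzCl, pyridine, DMAP (cat.), CH2Cl2, 0 °C → rt
Reagents that add atoms: benzoyl chloride (14), O=C(Cl)c1ccccc1
Why: DMAP-catalysed acylation of the only free hydroxyl installs the C7 benzoate of the target.

**Step 9**
Reactants: 15 methyl 2,3-anhydro-3-C-(benzoyloxymethyl)-4,6-O-benzylidene-α-D-allopyranoside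
Product: 16 methyl 2,3-anhydro-4-O-benzoyl-3-C-(benzoyloxymethyl)-6-bromo-6-deoxy-α-D-allopyranoside
Conditions: NBS, BaCO3, CCl4, reflux
Reagents that add atoms: N-bromosuccinimide, O=C1CCC(=O)N1Br
Why: In the Hanessian–Hullar reaction, radical bromination at the acetal carbon, ionisation and attack of bromide on the primary C-6 should give the 4-benzoate 6-bromide regioselectively, and the reaction tolerates 2,3-anhydro sugars and esters.

**Step 10**
Reactants: 16 methyl 2,3-anhydro-4-O-benzoyl-3-C-(benzoyloxymethyl)-6-bromo-6-deoxy-α-D-allopyranoside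
Product: 17 methyl 2,3-anhydro-4-O-benzoyl-3-C-(benzoyloxymethyl)-6-deoxy-α-D-ribo-hex-5-enopyranoside
Conditions: AgF, pyridine, rt, dark
Reagents that add atoms: none
Why: Silver-assisted E2 dehydrobromination can only remove H-5, so the exocyclic enol ether should form while both benzoates and the oxirane survive the mild, non-nucleophilic conditions.

**Step 11**
Reactants: 17 methyl 2,3-anhydro-4-O-benzoyl-3-C-(benzoyloxymethyl)-6-deoxy-α-D-ribo-hex-5-enopyranoside
Product: 19 (1S,2S,5R,6S)-2-benzoyloxy-1-(benzoyloxymethyl)-5-hydroxy-7-oxabicyclo[4.1.0]heptan-3-one, via mercurio keto-aldehyde 18 (not isolated)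
Conditions: Hg(OCOCF3)2 (5 mol %), acetone–H2O (2:1), rt
Reagents that add atoms: water, O; Hg(OCOCF3)2, O=C(O[Hg]OC(=O)C(F)(F)F)C(F)(F)F (its atoms remain only in 18)
Why: Divalent mercury adds to the electron-rich exocyclic enol ether (mercury to C-6, water to C-5), the hemiketal opens and methanol is lost from C-1 to give the α-mercurio ketone aldehyde 18, whose mercury-bearing carbon adds to the aldehyde and, after protonolysis of the O–Hg bond, returns the catalyst. This is the Ferrier carbocyclisation of 6-deoxyhex-5-enopyranosides, run here on a 2,3-anhydro sugar. The cyclohexanone ring closes in the 6-(enolexo)-exo-trig aldol mode and the new bond is C4–C5 of the target. The one new stereocentre, the carbinol C5, is expected from a chair-like aldol transition state with the hydroxyl trans to the neighbouring oxirane oxygen, but it is removed in step 12 and needs no control. The selectivity that matters is chemoselectivity: the mercury salt must engage the enol ether and not the oxirane or the esters, which the much higher nucleophilicity of the enol ether, the catalytic loading and the near-neutral medium should secure. Only C-6 can carry mercury, so a single aldol mode is open.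

**Step 12**
Reactants: 19 (1S,2S,5R,6S)-2-benzoyloxy-1-(benzoyloxymethyl)-5-hydroxy-7-oxabicyclo[4.1.0]heptan-3-one
Product: 21 (1S,2S,6S)-2-benzoyloxy-1-(benzoyloxymethyl)-7-oxabicyclo[4.1.0]hept-4-en-3-one, via C5 mesylate 20 (not isolated)
Conditions: MsCl (1.2 equiv), Et3N (2.2 equiv), CH2Cl2, 0 °C, prompt work-up
Reagents that add atoms: methanesulfonyl chloride, CS(=O)(=O)Cl (its atoms remain only in 20)
Why: Mesylation followed by E1cB elimination through the C4 enolate gives the conjugated enone, because mesylate leaves far more readily than the β-oxirane oxygen on the other flank, and the limited base, low temperature and short contact time should suppress enolisation at C2 (oxirane opening and aromatisation).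

**Step 13**
Reactants: 21 (1S,2S,6S)-2-benzoyloxy-1-(benzoyloxymethyl)-7-oxabicyclo[4.1.0]hept-4-en-3-one
Product: 22 [(1S,2R,3R,6S)-2-benzoyloxy-3-hydroxy-7-oxabicyclo[4.1.0]hept-4-en-1-yl]methyl benzoate (target; oxirane oxygen, C2 benzoate and C3 hydroxyl all cis)
Conditions: NaBH4, CeCl3·7H2O, MeOH, −78 °C
Reagents that add atoms: none
Why: Luche reduction adds hydride 1,2 to the enone and should do so on the face opposite the C2 benzoate and the oxirane oxygen (anti to the α-C–O bond in the Felkin–Anh sense on a nearly flat ring), placing the C3 hydroxyl cis to the C2 benzoate, while the low temperature spares the esters and the vinyl oxirane.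

**Compound list**

1 | methyl α-D-mannopyranoside | CO[C@H]1O[C@H](CO)[C@@H](O)[C@H](O)[C@@H]1O | starting material
2 | benzaldehyde dimethyl acetal | COC(OC)c1ccccc1 | starting material
3 | methyl 4,6-O-[(R)-benzylidene]-α-D-mannopyranoside | CO[C@H]1O[C@@H]2CO[C@@H](c3ccccc3)O[C@H]2[C@H](O)[C@@H]1O | intermediate
4 | methyl 4,6-O-benzylidene-2,3-O-(dibutylstannylene)-α-D-mannopyranoside | CO[C@H]1O[C@@H]2CO[C@@H](c3ccccc3)O[C@H]2[C@@H]4O[Sn](CCCC)(CCCC)O[C@H]14 | intermediate (not isolated)
5 | methyl 4,6-O-benzylidene-3-O-(4-methoxybenzyl)-α-D-mannopyranoside | CO[C@H]1O[C@@H]2CO[C@@H](c3ccccc3)O[C@H]2[C@H](OCc4ccc(OC)cc4)[C@@H]1O | intermediate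
6 | methyl 4,6-O-benzylidene-2-O-methanesulfonyl-3-O-(4-methoxybenzyl)-α-D-mannopyranoside | CO[C@H]1O[C@@H]2CO[C@@H](c3ccccc3)O[C@H]2[C@H](OCc4ccc(OC)cc4)[C@@H]1OS(C)(=O)=O | intermediate
7 | methyl 4,6-O-benzylidene-2-O-methanesulfonyl-α-D-mannopyranoside | CO[C@H]1O[C@@H]2CO[C@@H](c3ccccc3)O[C@H]2[C@H](O)[C@@H]1OS(C)(=O)=O | intermediate
8 | methyl 4,6-O-benzylidene-2-O-methanesulfonyl-α-D-arabino-hexopyranosid-3-ulose | CO[C@H]1O[C@@H]2CO[C@@H](c3ccccc3)O[C@H]2C(=O)[C@@H]1OS(C)(=O)=O | intermediate
9 | vinylmagnesium bromide | C=C[Mg]Br | starting material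
10 | methyl 4,6-O-benzylidene-2-O-methanesulfonyl-3-C-vinyl-α-D-altropyranoside | CO[C@H]1O[C@@H]2CO[C@@H](c3ccccc3)O[C@H]2[C@](O)(C=C)[C@@H]1OS(C)(=O)=O | intermediate (not isolated)
11 | methyl 2,3-anhydro-4,6-O-benzylidene-3-C-vinyl-α-D-allopyranoside | CO[C@H]1O[C@@H]2CO[C@@H](c3ccccc3)O[C@H]2[C@@]4(C=C)O[C@@H]14 | intermediate
12 | methyl 2,3-anhydro-4,6-O-benzylidene-3-C-formyl-α-D-allopyranoside | CO[C@H]1O[C@@H]2CO[C@@H](c3ccccc3)O[C@H]2[C@@]4(C=O)O[C@@H]14 | intermediate (not isolated)
13 | methyl 2,3-anhydro-4,6-O-benzylidene-3-C-(hydroxymethyl)-α-D-allopyranoside | CO[C@H]1O[C@@H]2CO[C@@H](c3ccccc3)O[C@H]2[C@@]4(CO)O[C@@H]14 | intermediate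
14 | benzoyl chloride | O=C(Cl)c1ccccc1 | starting material
15 | methyl 2,3-anhydro-3-C-(benzoyloxymethyl)-4,6-O-benzylidene-α-D-allopyranoside | CO[C@H]1O[C@@H]2CO[C@@H](c3ccccc3)O[C@H]2[C@@]4(COC(=O)c5ccccc5)O[C@@H]14 | intermediate
16 | methyl 2,3-anhydro-4-O-benzoyl-3-C-(benzoyloxymethyl)-6-bromo-6-deoxy-α-D-allopyranoside | CO[C@H]1O[C@H](CBr)[C@@H](OC(=O)c3ccccc3)[C@@]2(COC(=O)c3ccccc3)O[C@@H]12 | intermediate
17 | methyl 2,3-anhydro-4-O-benzoyl-3-C-(benzoyloxymethyl)-6-deoxy-α-D-ribo-hex-5-enopyranoside | CO[C@H]1OC(=C)[C@@H](OC(=O)c3ccccc3)[C@@]2(COC(=O)c3ccccc3)O[C@@H]12 | intermediate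
18 | 2,3-anhydro-4-O-benzoyl-3-C-(benzoyloxymethyl)-6-deoxy-6-(trifluoroacetoxymercurio)-aldehydo-D-ribo-hexos-5-ulose | O=C[C@@H]1O[C@]1(COC(=O)c2ccccc2)[C@H](OC(=O)c3ccccc3)C(=O)C[Hg]OC(=O)C(F)(F)F | intermediate (not isolated)
19 | (1S,2S,5R,6S)-2-benzoyloxy-1-(benzoyloxymethyl)-5-hydroxy-7-oxabicyclo[4.1.0]heptan-3-one | O=C(OC[C@]12O[C@H]1[C@H](O)CC(=O)[C@H]2OC(=O)c1ccccc1)c1ccccc1 | intermediate
20 | (1S,2S,5R,6S)-2-benzoyloxy-1-(benzoyloxymethyl)-5-(methanesulfonyloxy)-7-oxabicyclo[4.1.0]heptan-3-one | O=C(OC[C@]12O[C@H]1[C@H](OS(C)(=O)=O)CC(=O)[C@H]2OC(=O)c1ccccc1)c1ccccc1 | intermediate (not isolated)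
21 | (1S,2S,6S)-2-benzoyloxy-1-(benzoyloxymethyl)-7-oxabicyclo[4.1.0]hept-4-en-3-one | O=C(OC[C@]12O[C@H]1C=CC(=O)[C@H]2OC(=O)c1ccccc1)c1ccccc1 | intermediate
22 | [(1S,2R,3R,6S)-2-benzoyloxy-3-hydroxy-7-oxabicyclo[4.1.0]hept-4-en-1-yl]methyl benzoate | O=C(OC[C@]12O[C@H]1C=C[C@@H](O)[C@H]2OC(=O)c1ccccc1)c1ccccc1 | target

**Step count**

Total: 13 steps. Longest linear sequence: 13 steps (from 1 to 22; the route is fully linear).

**Steps most likely to fail**

Step 6. The nucleophile may add along the axial trajectory, anti to the C-2 mesylate (polar Felkin–Anh control overriding the shielding by the anomeric methoxy group). That would give the C-3 epimer, which cannot close to the oxirane. The organometallic may also enolise the α-mesyloxy ketone.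

Step 11. The Lewis-acidic mercury salt and water may open the oxirane, or hydration of the epoxy aldehyde may stall the aldol closure. The fallback sets out from 17 and comes back at 19, forming the same C–C bond without mercury. NBS in wet THF at 0 °C would add bromine to C-6 and water to C-5; the hemiketal opens and loses methanol to give 2,3-anhydro-4-O-benzoyl-3-C-(benzoyloxymethyl)-6-bromo-6-deoxy-aldehydo-D-ribo-hexos-5-ulose F1. SmI2 (THF, −78 °C) would reduce the C–Br bond first, forming the samarium enolate regiospecifically at C-6, and the intramolecular Reformatsky-type aldol would give 19.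

Step 13. Facial selectivity may be poor or reversed, with hydride adding syn to the C2 benzoate. The fallback sets out from 21 and comes back at 22. The same reduction of 21 would then give mainly the C3 epimer, [(1S,2R,3S,6S)-2-benzoyloxy-3-hydroxy-7-oxabicyclo[4.1.0]hept-4-en-1-yl]methyl benzoate F2. Mitsunobu inversion (HCO2H, PPh3, DIAD, THF, 0 °C) would give the formate with the target configuration at C3, [(1S,2R,3R,6S)-2-benzoyloxy-3-formyloxy-7-oxabicyclo[4.1.0]hept-4-en-1-yl]methyl benzoate F3. Methanolysis of the formate (KHCO3, MeOH, 0 °C), to which the benzoates are inert, would give 22.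

**Further compounds**

F1 | step 11 | 2,3-anhydro-4-O-benzoyl-3-C-(benzoyloxymethyl)-6-bromo-6-deoxy-aldehydo-D-ribo-hexos-5-ulose | O=C[C@@H]1O[C@]1(COC(=O)c2ccccc2)[C@H](OC(=O)c3ccccc3)C(=O)CBr
F2 | step 13 | [(1S,2R,3S,6S)-2-benzoyloxy-3-hydroxy-7-oxabicyclo[4.1.0]hept-4-en-1-yl]methyl benzoate | O=C(OC[C@]12O[C@H]1C=C[C@H](O)[C@H]2OC(=O)c1ccccc1)c1ccccc1
F3 | step 13 | [(1S,2R,3R,6S)-2-benzoyloxy-3-formyloxy-7-oxabicyclo[4.1.0]hept-4-en-1-yl]methyl benzoate | O=C(OC[C@]12O[C@H]1C=C[C@@H](OC=O)[C@H]2OC(=O)c1ccccc1)c1ccccc1
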